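**Plan** (numbering: ring B = C1(aryl)–C2(CO2H)–C3(CO–O–malate)=C4–C4a–C8a; ring A = fused catechol with oxygens on C6 and C7; ring C = pendant catechol on C1)
Cuts: first the malate ester C–O bond; then C4–C4a and C1–C8a together, which removes ring A as 1,2-bis(benzyloxy)benzene and leaves a C1–C4 chain that is electrophilic at both ends, stored as a gamma-lactone (C1–O–CO–C3, a temporary ring) with C4 as an enol ether; last C3–C4 (formylation) and C1–C2 (aldol).
Enabling feature: C1 is benzylic to ring C, whose para oxygen makes the C1–O bond easy to ionise; C4 is at the aldehyde oxidation level (C3=C4 of the enoate); on ring A the adjacent carbons C8a and C4a lie para to the oxygens on C6 and C7, so a symmetric catechol diether can take both electrophiles with no regiochemical choice; rings A and C carry the same substituents, so it does not matter which aryl group ends up as ring A.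
Forward order: acyclic Evans aldol, then the gamma-lactone, then C4, then ring B by one acid-mediated [4+2] Friedel–Crafts annulation that opens the lactone and frees the C3 acid, then the malate ester, then global debenzylation.
Stereochemistry: C2 from the Evans syn aldol with (R)-4-benzyl-1,3-oxazolidin-2-one; the C1 centre of the lactone is erased and rebuilt trans to C2 in the annulation (substrate control); the malate centre comes from (S)-malic acid.

Key step: step 6

Assumption: the exocyclic C3=C4 enol and enol ether double bonds of the intermediates are drawn without E/Z assignment, because this geometry is lost in step 6.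

Step 1
Reactants: 1 methyl 4-chloro-4-oxobutanoate; 2 (R)-4-benzyl-1,3-oxazolidin-2-one
Product: 3 methyl 4-[(4R)-4-benzyl-2-oxo-1,3-oxazolidin-3-yl]-4-oxobutanoate
Conditions: Et3N, DMAP (cat.), CH2Cl2, 0 °C → rt
Reagents that add atoms: none
Why: N-acylation of the oxazolidinone by the acid chloride under nucleophilic catalysis should give the imide without touching the stereocentre of the auxiliary.

Step 2
Reactants: 3 methyl 4-[(4R)-4-benzyl-2-oxo-1,3-oxazolidin-3-yl]-4-oxobutanoate; 4 3,4-bis(benzyloxy)benzaldehyde
Product: 6 methyl (3R,4R)-4-[3,4-bis(benzyloxy)phenyl]-3-{[(4R)-4-benzyl-2-oxo-1,3-oxazolidin-3-yl]carbonyl}-4-hydroxybutanoate, via Z-boron enolate 5 (not isolated)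
Conditions: Bu2BOTf, i-Pr2NEt, CH2Cl2, −78 → 0 °C; 4, −78 → 0 °C; H2O2, MeOH/pH 7 buffer
Reagents that add atoms: none
Why: Evans syn aldol reaction, in which only the imide side of the succinate is enolised and the Z-boron enolate should add to the aldehyde through a closed chair transition state whose enolate face is chosen by the benzyl group of the (R)-auxiliary, which sets C2 (and, for the time being, C1).

Step 3
Reactants: 6 methyl (3R,4R)-4-[3,4-bis(benzyloxy)phenyl]-3-{[(4R)-4-benzyl-2-oxo-1,3-oxazolidin-3-yl]carbonyl}-4-hydroxybutanoate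
Product: 8 (2R,3R)-2-[3,4-bis(benzyloxy)phenyl]-5-oxooxolane-3-carboxylic acid, via hydroxy diacid 7 (not isolated)
Conditions: LiOH, H2O2, THF/H2O, 0 °C → rt; Na2SO3; then 2 M HCl (pH 1), rt
Reagents that add atoms: hydrogen peroxide OO; lithium hydroxide [Li+].[OH-]
Why: Hydroperoxide cleavage of the exocyclic imide carbonyl and saponification of the methyl ester, followed by acid lactonisation of the gamma-hydroxy acid, should give the five-membered lactone with retention at both centres (syn aldol gives the trans lactone) and return the auxiliary.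

Step 4
Reactants: 8 (2R,3R)-2-[3,4-bis(benzyloxy)phenyl]-5-oxooxolane-3-carboxylic acid
Product: 10 (2R,3R)-2-[3,4-bis(benzyloxy)phenyl]-4-(hydroxymethylidene)-5-oxooxolane-3-carboxylic acid, via dilithium dianion 9 (not isolated)
Conditions: LiN(SiMe3)2 (3 equiv), THF, −78 °C; HCO2Et, −78 → 0 °C; 1 M HCl
Reagents that add atoms: ethyl formate CCOC=O
Why: Claisen formylation of the lactone enolate within the carboxylate dianion, in which the carboxylate keeps the C2–H from being removed and so should block both epimerisation and the Stobbe-type beta-elimination that would open the lactone.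

Step 5
Reactants: 10 (2R,3R)-2-[3,4-bis(benzyloxy)phenyl]-4-(hydroxymethylidene)-5-oxooxolane-3-carboxylic acid
Product: 12 benzyl (2R,3R)-2-[3,4-bis(benzyloxy)phenyl]-4-(methoxymethylidene)-5-oxooxolane-3-carboxylate, via benzyl ester 11 (not isolated)
Conditions: BnBr (1.05 equiv), KHCO3, DMF, rt; then Me2SO4, K2CO3, rt
Reagents that add atoms: benzyl bromide BrCc1ccccc1; dimethyl sulfate COS(=O)(=O)OC
Why: Two O-alkylations in order of acidity (SN2 benzylation of the carboxylate, then O-methylation of the formyl-lactone enolate by the hard electrophile dimethyl sulfate) should give the C2 benzyl ester and fix C4 as an enol ether, which cannot decarboxylate once the lactone opens in step 6.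

Step 6
Reactants: 12 benzyl (2R,3R)-2-[3,4-bis(benzyloxy)phenyl]-4-(methoxymethylidene)-5-oxooxolane-3-carboxylate; 13 1,2-bis(benzyloxy)benzene (3 equiv)
Product: 15 (1R,2S)-6,7-bis(benzyloxy)-1-[3,4-bis(benzyloxy)phenyl]-2-[(benzyloxy)carbonyl]-1,2-dihydronaphthalene-3-carboxylic acid, via diaryl acid 14 (not isolated)
Conditions: TFA (10 equiv), (CF3)2CHOH/CH2Cl2 1:4, 0 °C → rt
Reagents that add atoms: none
Why: Proposed new method: in TFA/(CF3)2CHOH the lactone C1–O bond of 12 should ionise like a 4-alkoxybenzyl ester, the benzylic cation (stabilised by the para benzyloxy group of ring C) should be captured by the symmetric arene 13 at a carbon para to oxygen to give 14, and the neighbouring arene carbon (para to the second oxygen) should then add to C4 of the O-protonated beta-methoxyacrylic acid and expel methanol, which restores C3=C4 in conjugation with ring A. The closest known reaction types are the Friedel–Crafts ring-opening alkylation of arenes by gamma-aryl-gamma-butyrolactones, the one-pot annulation of arenes with gamma-butyrolactone to 1-tetralones, the Bradsher cyclodehydration and the acid cyclisation of dibenzylidenesuccinates to 1-aryl-1,2-dihydronaphthalenes, but their merger into one intermolecular annulation on an alpha-(alkoxymethylidene) lactone has not been shown. Ring B is the only ring that closes, by a 6-endo-trig Friedel–Crafts conjugate addition of C4a to C4, while the temporary lactone ring opens and frees the C3 carboxylic acid. C1 is the only new stereocentre: in 14 its two aryl groups are identical, and the untouched C2 centre should select the diastereotopic aryl group whose ring closure leaves the other aryl group pseudoaxial and anti to the pseudoaxial C2 ester (less allylic 1,2 strain with the C3 carboxyl, no peri contact with C8–H), which gives the trans (1R,2S) isomer. The step needs regiocontrol on ring A, secured by the symmetry of 13 and its two para-directing oxygens, and retention at C2, secured if capture of the cation outruns loss of the C2 proton (excess 13, low temperature, an acid too weak to re-protonate an arylidene by-product). Should 13 add to C4 first, the arylidene lactone so formed should ionise at C1 and cyclise to the same product.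

Step 7
Reactants: 15 (1R,2S)-6,7-bis(benzyloxy)-1-[3,4-bis(benzyloxy)phenyl]-2-[(benzyloxy)carbonyl]-1,2-dihydronaphthalene-3-carboxylic acid; 16 dibenzyl (S)-malate
Product: 17 dibenzyl (2S)-2-({[(1R,2S)-6,7-bis(benzyloxy)-1-[3,4-bis(benzyloxy)phenyl]-2-[(benzyloxy)carbonyl]-1,2-dihydronaphthalen-3-yl]carbonyl}oxy)butanedioate
Conditions: DCC, DMAP (cat.), CH2Cl2, 0 °C → rt
Reagents that add atoms: none
Why: Steglich esterification of the conjugated C3 acid with the secondary alcohol of the malate should leave the malate C–O bond and hence its (S) configuration untouched, while the low temperature and the small amount of DMAP limit deprotonation at C2.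

Step 8
Reactants: 17 dibenzyl (2S)-2-({[(1R,2S)-6,7-bis(benzyloxy)-1-[3,4-bis(benzyloxy)phenyl]-2-[(benzyloxy)carbonyl]-1,2-dihydronaphthalen-3-yl]carbonyl}oxy)butanedioate
Product: 18 (2S)-2-({[(1R,2S)-2-carboxy-1-(3,4-dihydroxyphenyl)-6,7-dihydroxy-1,2-dihydronaphthalen-3-yl]carbonyl}oxy)butanedioic acid (target)
Conditions: BCl3, C6HMe5, CH2Cl2, −78 → −20 °C; MeOH/H2O
Reagents that add atoms: none
Why: Lewis acid debenzylation with pentamethylbenzene as a non-basic benzyl cation scavenger should remove the four aryl benzyl ethers and the three benzyl esters without hydrogenating the C3=C4 double bond or cleaving the secondary alkyl ester.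

**Compound list**
1 | methyl 4-chloro-4-oxobutanoate | COC(=O)CCC(=O)Cl | starting material
2 | (R)-4-benzyl-1,3-oxazolidin-2-one | O=C1N[C@H](Cc2ccccc2)CO1 | starting material
3 | methyl 4-[(4R)-4-benzyl-2-oxo-1,3-oxazolidin-3-yl]-4-oxobutanoate | COC(=O)CCC(=O)N1[C@H](Cc2ccccc2)COC1=O | intermediate
4 | 3,4-bis(benzyloxy)benzaldehyde | O=Cc1ccc(OCc2ccccc2)c(OCc2ccccc2)c1 | starting material
5 | methyl (Z)-4-[(4R)-4-benzyl-2-oxo-1,3-oxazolidin-3-yl]-4-[(dibutylboranyl)oxy]but-3-enoate (Z-boron enolate) | CCCCB(CCCC)O/C(=C\CC(=O)OC)N1[C@H](Cc2ccccc2)COC1=O | intermediate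
6 | methyl (3R,4R)-4-[3,4-bis(benzyloxy)phenyl]-3-{[(4R)-4-benzyl-2-oxo-1,3-oxazolidin-3-yl]carbonyl}-4-hydroxybutanoate | COC(=O)C[C@@H](C(=O)N1[C@H](Cc2ccccc2)COC1=O)[C@@H](O)c1ccc(OCc2ccccc2)c(OCc2ccccc2)c1 | intermediate
7 | (2R)-2-{(R)-[3,4-bis(benzyloxy)phenyl](hydroxy)methyl}butanedioic acid | OC(=O)C[C@@H](C(=O)O)[C@@H](O)c1ccc(OCc2ccccc2)c(OCc2ccccc2)c1 | intermediate
8 | (2R,3R)-2-[3,4-bis(benzyloxy)phenyl]-5-oxooxolane-3-carboxylic acid (trans lactone) | O=C1C[C@@H](C(=O)O)[C@H](c2ccc(OCc3ccccc3)c(OCc3ccccc3)c2)O1 | intermediate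
9 | dilithium salt of 8 (carboxylate and lactone enolate) | [Li+].[Li+].[O-]C1=C[C@@H](C([O-])=O)[C@H](c2ccc(OCc3ccccc3)c(OCc3ccccc3)c2)O1 | intermediate
10 | (2R,3R)-2-[3,4-bis(benzyloxy)phenyl]-4-(hydroxymethylidene)-5-oxooxolane-3-carboxylic acid | O=C1C(=CO)[C@@H](C(=O)O)[C@H](c2ccc(OCc3ccccc3)c(OCc3ccccc3)c2)O1 | intermediate
11 | benzyl (2R,3R)-2-[3,4-bis(benzyloxy)phenyl]-4-(hydroxymethylidene)-5-oxooxolane-3-carboxylate | O=C1C(=CO)[C@@H](C(=O)OCc2ccccc2)[C@H](c2ccc(OCc3ccccc3)c(OCc3ccccc3)c2)O1 | intermediate
12 | benzyl (2R,3R)-2-[3,4-bis(benzyloxy)phenyl]-4-(methoxymethylidene)-5-oxooxolane-3-carboxylate | O=C1C(=COC)[C@@H](C(=O)OCc2ccccc2)[C@H](c2ccc(OCc3ccccc3)c(OCc3ccccc3)c2)O1 | intermediate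
13 | 1,2-bis(benzyloxy)benzene | c1ccc(OCc2ccccc2)c(OCc2ccccc2)c1 | starting material
14 | (3S)-3-[(benzyloxy)carbonyl]-4,4-bis[3,4-bis(benzyloxy)phenyl]-2-(methoxymethylidene)butanoic acid | COC=C(C(=O)O)[C@@H](C(=O)OCc1ccccc1)C(c1ccc(OCc2ccccc2)c(OCc2ccccc2)c1)c1ccc(OCc2ccccc2)c(OCc2ccccc2)c1 | intermediate
15 | (1R,2S)-6,7-bis(benzyloxy)-1-[3,4-bis(benzyloxy)phenyl]-2-[(benzyloxy)carbonyl]-1,2-dihydronaphthalene-3-carboxylic acid | OC(=O)C1=Cc2cc(OCc3ccccc3)c(OCc3ccccc3)cc2[C@@H](c2ccc(OCc3ccccc3)c(OCc3ccccc3)c2)[C@@H]1C(=O)OCc1ccccc1 | intermediate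
16 | dibenzyl (S)-malate (dibenzyl (2S)-2-hydroxybutanedioate) | O=C(OCc1ccccc1)C[C@H](O)C(=O)OCc1ccccc1 | starting material
17 | dibenzyl (2S)-2-({[(1R,2S)-6,7-bis(benzyloxy)-1-[3,4-bis(benzyloxy)phenyl]-2-[(benzyloxy)carbonyl]-1,2-dihydronaphthalen-3-yl]carbonyl}oxy)butanedioate | O=C(OCc1ccccc1)C[C@H](OC(=O)C1=Cc2cc(OCc3ccccc3)c(OCc3ccccc3)cc2[C@@H](c2ccc(OCc3ccccc3)c(OCc3ccccc3)c2)[C@@H]1C(=O)OCc1ccccc1)C(=O)OCc1ccccc1 | intermediate
18 | (2S)-2-({[(1R,2S)-2-carboxy-1-(3,4-dihydroxyphenyl)-6,7-dihydroxy-1,2-dihydronaphthalen-3-yl]carbonyl}oxy)butanedioic acid | O=C(O)C[C@H](OC(=O)C1=Cc2cc(O)c(O)cc2[C@@H](c2ccc(O)c(O)c2)[C@@H]1C(=O)O)C(=O)O | target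

Total step count: 8. Longest linear sequence: 8 steps (1 and 2 to 18).

**Steps most likely to fail**

Step 6 (proposed new method). Several processes may divert the cascade: loss of the C2 proton from the C1 cation, which opens the lactone to an arylidene succinate and, if reversible, erodes the C2 configuration; a second intermolecular arylation at C4 before the ring closes; or transfer of benzyl groups from oxygen to the excess arene. The fallback uses known chemistry and makes the two bonds one after the other. It sets out from 8. The dianion of 8 (LiN(SiMe3)2, 2.2 equiv, THF, −78 °C) is condensed with a second equivalent of aldehyde 4 to give the aldol adduct (2R,3R)-2-[3,4-bis(benzyloxy)phenyl]-4-{[3,4-bis(benzyloxy)phenyl](hydroxy)methyl}-5-oxooxolane-3-carboxylic acid F1, a mixture at the two new centres, both of which are lost later. Benzylation of the carboxylate (BnBr, KHCO3, DMF) gives its benzyl ester F2. TFA in CH2Cl2 at 0 °C should then dehydrate the benzylic carbinol to the (E)-arylidene lactone and close ring B by Friedel–Crafts attack of that aryl ring on the C1 cation formed by ionisation of the lactone C–O bond. This is the classical arylidene-lactone sequence of cyclolignan synthesis, in which ring A and C4 come from the aldehyde. It comes back to the route at 15.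

Step 4. Proton transfer within the dianion to C2 may be followed by beta-elimination of the lactone carboxylate (Stobbe-type ring opening), or C-formylation may stay incomplete. The fallback sets out from 8 and installs C4 without an amide base. Benzylation (BnBr, KHCO3, DMF) gives benzyl (2R,3R)-2-[3,4-bis(benzyloxy)phenyl]-5-oxooxolane-3-carboxylate F3. Aminomethylenation with tert-butoxybis(dimethylamino)methane (toluene, 70 °C) should give the enaminone benzyl (2R,3R)-2-[3,4-bis(benzyloxy)phenyl]-4-[(dimethylamino)methylidene]-5-oxooxolane-3-carboxylate F4. Hydrolysis with dilute HCl in THF gives 11, which is O-methylated as in the second stage of step 5. The fallback comes back to the route at 12.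

Step 8. Cleavage of the three benzyl esters may stay incomplete at the low temperature that the ester link and the free catechols tolerate, or benzyl cations may escape the scavenger and alkylate the freed catechol rings. The fallback sets out from 17 and replaces Lewis acid ionisation by silane-mediated hydrogenolysis (PdCl2, Et3SiH, Et3N, CH2Cl2, rt), which should spare the C3=C4 double bond and give the heptakis(triethylsilyl) derivative of the target (three silyl esters, four aryl silyl ethers) F5. Mild solvolysis (dilute citric acid, MeOH/H2O) then frees all seven groups. It comes back to the route at 18.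

**Further compounds**
F1 | step 6 | (2R,3R)-2-[3,4-bis(benzyloxy)phenyl]-4-{[3,4-bis(benzyloxy)phenyl](hydroxy)methyl}-5-oxooxolane-3-carboxylic acid | O=C1C(C(O)c2ccc(OCc3ccccc3)c(OCc3ccccc3)c2)[C@@H](C(=O)O)[C@H](c2ccc(OCc3ccccc3)c(OCc3ccccc3)c2)O1
F2 | step 6 | benzyl (2R,3R)-2-[3,4-bis(benzyloxy)phenyl]-4-{[3,4-bis(benzyloxy)phenyl](hydroxy)methyl}-5-oxooxolane-3-carboxylate | O=C1C(C(O)c2ccc(OCc3ccccc3)c(OCc3ccccc3)c2)[C@@H](C(=O)OCc2ccccc2)[C@H](c2ccc(OCc3ccccc3)c(OCc3ccccc3)c2)O1
F3 | step 4 | benzyl (2R,3R)-2-[3,4-bis(benzyloxy)phenyl]-5-oxooxolane-3-carboxylate | O=C1C[C@@H](C(=O)OCc2ccccc2)[C@H](c2ccc(OCc3ccccc3)c(OCc3ccccc3)c2)O1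
F4 | step 4 | benzyl (2R,3R)-2-[3,4-bis(benzyloxy)phenyl]-4-[(dimethylamino)methylidene]-5-oxooxolane-3-carboxylate | O=C1C(=CN(C)C)[C@@H](C(=O)OCc2ccccc2)[C@H](c2ccc(OCc3ccccc3)c(OCc3ccccc3)c2)O1
F5 | step 8 | heptakis(triethylsilyl) derivative of 18 (three triethylsilyl esters, four aryl triethylsilyl ethers) | CC[Si](CC)(CC)OC(=O)C[C@H](OC(=O)C1=Cc2cc(O[Si](CC)(CC)CC)c(O[Si](CC)(CC)CC)cc2[C@@H](c2ccc(O[Si](CC)(CC)CC)c(O[Si](CC)(CC)CC)c2)[C@@H]1C(=O)O[Si](CC)(CC)CC)C(=O)O[Si](CC)(CC)CC
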